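## Analysis of the target

Target **8** is an acyclic diarylnonanoid whose nine-carbon chain is numbered from the ketone carbon C1 to the benzylic carbon C9, with ring B (2,6-dihydroxyphenyl) on C1, ring A (4-hydroxy-3-methoxyphenyl, guaiacyl) on C9 and eight unbranched methylenes C2–C9 between them. It has no stereocentre and no ring to close, so the task is one of connectivity and functional-group economy. The sensitive groups are three free phenols, acidic and oxidisable (the 4-alkylguaiacol most of all), and an aryl ketone that is hydrogen-bonded to both ortho hydroxyls. The methyl ether of ring A has to survive to the end, so methyl ethers cannot protect the other phenols, because no demethylation would tell them apart. The difficulty lies in the position of the acyl group on ring B: it sits on the carbon between the two hydroxyls, a site that electrophilic acylation of a resorcinol avoids in favour of the 4-position and that carbanion chemistry reaches only with both oxygens masked and later released. The strategy rests on the fact that C1 is bonded to the ring B carbon flanked by two equivalent hydroxyls, so that at the aldehyde oxidation level this half of the molecule is 2,6-dihydroxybenzaldehyde **7**. An ortho hydroxyl of **7** can hold a rhodium centre next to the formyl C–H, and the symmetry of ring B means that either hydroxyl gives the same chelate, so the directing group is already part of the target and ring B needs no protecting group.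

## Retrosynthetic reasoning

**C1–C2 bond.** Target **8** is cut between the carbonyl carbon C1 and C2, giving 2,6-dihydroxybenzaldehyde **7** and the terminal alkene 2-methoxy-4-(oct-7-en-1-yl)phenol **6**. This cut leaves C1 on ring B as a formyl group, and the two alkene carbons of **6** become C2 and C3. A cut at the aryl–C1 bond or at C2–C3 would call for a metalated or enolised ring B fragment with both ortho oxygens protected. The chosen cut needs no protecting group on ring B, no redox adjustment and wastes no atoms. The forward reaction must add the formyl C–H of **7** across the alkene of **6** with the acyl carbon on the terminal carbon, and must avoid branched addition, double-bond migration and decarbonylation.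

**O–Si bond on ring A.** Alkene **6** is traced back to its silyl ether, tert-butyl[2-methoxy-4-(oct-7-en-1-yl)phenoxy]dimethylsilane **5**. The phenol proton would quench the organometallic reagent used to attach the chain, so it is masked for that step only. It is unmasked before the final step so that the hydroacylation delivers **8** directly.

**Ring A–C9 bond.** Silyl ether **5** is cut between ring A and the benzylic carbon C9. This gives the arylmagnesium bromide **4** and 8-bromooct-1-ene **3**, which brings all eight remaining chain carbons together with the terminal alkene. A cut inside the chain would need two bifunctional pieces, and a carbonyl-based bond formation at C9 would leave a benzylic oxygen to be removed without touching the alkene. The forward reaction is a copper-catalysed substitution at a primary bromide by an aryl nucleophile; it has to outrun homocoupling and elimination, and it leaves the distal alkene alone.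

**C–Mg and O–Si bonds.** Grignard reagent **4** comes from metal insertion into the C–Br bond of (4-bromo-2-methoxyphenoxy)(tert-butyl)dimethylsilane **2**, which is the silyl ether of commercial 4-bromo-2-methoxyphenol **1**. The bromine of **1** already marks the carbon that will carry the chain, so no regiochemical question arises on ring A.

## Alternatives that were turned down

**Alternative 1: Claisen closure of ring B, aromatised afterwards.**
- Disconnection: ring B itself is opened at the bond between the acyl-bearing ring carbon and one oxygen-bearing ring carbon. The open-chain precursor is methyl 15-[4-(benzyloxy)-3-methoxyphenyl]-5,7-dioxopentadecanoate A2.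
- Key forward reaction: NaOMe forms the enolate at C6, between the two ketones of A2. This carbon attacks the ester carbonyl in a six-membered Claisen closure to give 2-{9-[4-(benzyloxy)-3-methoxyphenyl]nonanoyl}cyclohexane-1,3-dione A1.
- For: in A1 the acyl group lies between the two ring oxygens by construction, so the ring closure has no regioisomer problem. On that point it is stronger than a hydroacylation, which has to choose between linear and branched addition.
- Against: A1 is at the cyclohexanedione level and needs a forcing dehydrogenation to reach the resorcinol level, one that must spare the benzylic C–H bonds at C9 and in the benzyl ether. The doubly stabilised enolate of A2 is a weak nucleophile towards an unactivated ester. A1 can also undergo retro-Claisen cleavage by the same alkoxide. A2 takes several steps to assemble, and a benzyl group must be put on and taken off.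
- Comparison: the route through A2 and A1 builds from scratch a ring that can be bought as **7** with the correct substitution, and it pays for this with a redox correction. The chosen route gives up the regiochemical certainty of the ring closure in exchange for four steps and no change of oxidation state.

**Alternative 2: hydrogen-borrowing alkylation of a methyl ketone.**
- Disconnection: the C2–C3 bond. The partners are 1-[2,6-bis(benzyloxy)phenyl]ethan-1-one A4 and 7-[4-(benzyloxy)-3-methoxyphenyl]heptan-1-ol A5.
- Key forward reaction: [Cp*IrCl2]2 with KOH oxidises A5 transiently to its aldehyde. Aldol condensation with A4 gives an enone, which takes back the stored hydride to give 1-[2,6-bis(benzyloxy)phenyl]-9-[4-(benzyloxy)-3-methoxyphenyl]nonan-1-one A3.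
- For: water is the only by-product on the way to A3. The two ortho benzyloxy groups of A4 twist the carbonyl out of the ring plane and shield it, which disfavours ketone reduction and double alkylation. The reaction does not depend on a finely tuned ligand, so it is probably the safer of the two central steps.
- Against: the hot, strongly basic medium excludes free phenols, since a phenoxide ortho to the ketone would suppress enolisation. A3 therefore carries three benzyl ethers and needs a triple hydrogenolysis at the end. A5 needs a multi-step synthesis about as long as the whole route to **6**. The C2–C3 cut makes no use of the ortho hydroxyl.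
- Comparison: reaching the target through A3 takes roughly twice as many steps as the chosen route. The chosen route carries more risk in its central step, but it uses one transient silyl group and assembles the target from commercial **7** in the final operation.

**Alternative 3: cross-metathesis with a eugenol-derived guaiacyl end.**
- Disconnection: the C7=C8 double bond of an unsaturated precursor. The partners are eugenol A7 and 1-[2,6-bis(benzyloxy)phenyl]oct-7-en-1-one A8.
- Key forward reaction: the second-generation Grubbs catalyst RuCl2(=CHPh)(H2IMes)(PCy3) exchanges the alkylidenes of A7 and A8 to give (E)-1-[2,6-bis(benzyloxy)phenyl]-9-(4-hydroxy-3-methoxyphenyl)non-7-en-1-one A6. A later hydrogenation of A6 would saturate the alkene and remove both benzyl groups in one operation.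
- For: A7 is a cheap guaiacyl block that already carries C9 and C8 and tolerates metathesis as the free phenol. The alkene geometry of A6 is irrelevant, because the double bond is hydrogenated afterwards. Metathesis is the more general and less ligand-sensitive reaction.
- Against: A7 and A8 are both unhindered terminal alkenes of similar reactivity, so homodimers compete unless one partner is used in large excess. Allylarenes such as A7 tend to isomerise into conjugation under ruthenium hydride species, and metathesis of the isomer would give a chain one carbon short, a homologue of A6 that is very hard to separate. A8 needs benzylation, an organometallic addition and an oxidation before the metathesis. The final hydrogenation of A6 must stop short of the aryl ketone.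
- Comparison: the route through A6 takes five steps and two protecting groups on ring B, against four steps and none. The typical impurity of the hydroacylation is a branched constitutional isomer, which should be easier to remove than a homologue.

Key step: step 4

Remark on the chemistry: the guaiacyl hydroxyl of **6** is left free in step 4 on the assumption that catalytic K3PO4 deprotonates only the much more acidic ortho-hydroxybenzaldehyde **7**. The ligand is a single enantiomer for availability only, since no stereocentre is formed.

## Route

Step 1
Reactants: 1 4-bromo-2-methoxyphenol
Product: 2 (4-bromo-2-methoxyphenoxy)(tert-butyl)dimethylsilane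
Conditions: TBSCl, imidazole, DMF, 0 °C to rt
Reagents that add atoms: tert-butyldimethylsilyl chloride, CC(C)(C)[Si](C)(C)Cl
Why: Standard phenol silylation with imidazole as base and silyl-transfer agent; it removes the acidic proton that would quench the Grignard reagent of step 2, and the aryl bromide and methyl ether are inert.

Step 2
Reactants: 2 (4-bromo-2-methoxyphenoxy)(tert-butyl)dimethylsilane; 3 8-bromooct-1-ene
Product: 5 tert-butyl[2-methoxy-4-(oct-7-en-1-yl)phenoxy]dimethylsilane, via arylmagnesium bromide 4 (not isolated)
Conditions: Mg, 1,2-dibromoethane (cat.), THF, reflux; then 3, Li2CuCl4 (3 mol%), THF/NMP, 0 °C to rt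
Reagents that add atoms: none
Why: Magnesium inserts into the aryl bromide (the silyl ether is para to the new C–Mg bond, so no silyl migration is possible), and the Grignard reagent then alkylates at the primary bromide in a Kochi-type copper-catalysed sp2–sp3 cross-coupling. The aryl silyl ether and the remote terminal alkene are spectators to the organocopper intermediate, and substitution at an unhindered primary bromide should outpace elimination.

Step 3
Reactants: 5 tert-butyl[2-methoxy-4-(oct-7-en-1-yl)phenoxy]dimethylsilane
Product: 6 2-methoxy-4-(oct-7-en-1-yl)phenol
Conditions: TBAF, THF, 0 °C; H2O work-up
Reagents that add atoms: none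
Why: Fluoride-induced desilylation of an aryl silyl ether, driven by the strength of the Si–F bond and the good phenoxide leaving group; the alkene and the methyl ether are untouched.

Step 4
Reactants: 6 2-methoxy-4-(oct-7-en-1-yl)phenol; 7 2,6-dihydroxybenzaldehyde
Product: 8 1-(2,6-dihydroxyphenyl)-9-(4-hydroxy-3-methoxyphenyl)nonan-1-one
Conditions: [Rh(cod)Cl]2 (2.5 mol%), (Ra,R,R)-SIPHOS-PE phosphoramidite (10 mol%), K3PO4 (10 mol%), 1,2-dichloroethane, 70 °C, under argon
Reagents that add atoms: none
Why: K3PO4 deprotonates one of the two equivalent ortho hydroxyls of 7, which are far more acidic than the guaiacyl hydroxyl of 6, and the phenoxide binds monovalent rhodium. Oxidative addition of the formyl C–H then gives a five-membered acyl hydride chelate of trivalent rhodium, in which O,C-chelation disfavours the carbonyl de-insertion that leads to decarbonylation. The terminal alkene of 6 coordinates and inserts into Rh–H with the metal on the terminal carbon, the future C2, and C–C reductive elimination forms the C1–C2 bond and returns monovalent rhodium, after which proton exchange with a further molecule of 7 releases 8. The closest known reaction type is the rhodium/phosphoramidite-catalysed, phenol-directed intermolecular hydroacylation of unactivated terminal alkenes by salicylaldehydes, which is linear-selective. No ring is closed and no stereocentre is formed. The step needs linear over branched insertion, no migration of the double bond along the chain and no decarbonylation. The monosubstituted, unhindered alkene and the bulky spirocyclic phosphoramidite should secure this, because the secondary alkyl is crowded and can revert by β-hydride elimination while reductive elimination from the primary alkyl is faster. The mirror symmetry of 7 removes any question of which hydroxyl directs, and the guaiacyl phenol of 6 has no neighbouring formyl group and cannot enter the cycle.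

## Compound list

1 | 4-bromo-2-methoxyphenol | COc1cc(Br)ccc1O | starting material
2 | (4-bromo-2-methoxyphenoxy)(tert-butyl)dimethylsilane | COc1cc(Br)ccc1O[Si](C)(C)C(C)(C)C | intermediate
3 | 8-bromooct-1-ene | C=CCCCCCCBr | starting material
4 | {4-[(tert-butyldimethylsilyl)oxy]-3-methoxyphenyl}magnesium bromide | COc1cc([Mg]Br)ccc1O[Si](C)(C)C(C)(C)C | intermediate
5 | tert-butyl[2-methoxy-4-(oct-7-en-1-yl)phenoxy]dimethylsilane | C=CCCCCCCc1ccc(O[Si](C)(C)C(C)(C)C)c(OC)c1 | intermediate
6 | 2-methoxy-4-(oct-7-en-1-yl)phenol | C=CCCCCCCc1ccc(O)c(OC)c1 | intermediate
7 | 2,6-dihydroxybenzaldehyde | O=Cc1c(O)cccc1O | starting material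
8 | 1-(2,6-dihydroxyphenyl)-9-(4-hydroxy-3-methoxyphenyl)nonan-1-one | COc1cc(CCCCCCCCC(=O)c2c(O)cccc2O)ccc1O | target

## Step count and risk

Total step count: 4. Longest linear sequence: 4 steps (1 → 2 → 5 → 6 → 8); 3 and 7 are bought and enter in steps 2 and 4.

**Step 4 (key step).**
- What may go wrong: hydride insertion with the opposite regiochemistry, which leads to branched addition. Rhodium hydride may also move the double bond of 6 inward, away from the reactive terminal position. Decarbonylation of the acyl rhodium hydride would consume 7 and poison the catalyst as a carbonyl complex; the two ortho substituents on the acyl group could slow reductive elimination and give this pathway more time. Product inhibition through chelation of the metal by the hydroxy ketone is a further risk.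
- Fallback: set out from silyl ether 5 and replace the one-step hydroacylation by a stepwise equivalent, returning at 8. Linear-selective hydroformylation of 5 (Rh(acac)(CO)2, Xantphos, CO/H2, toluene, 80 °C) should install C1 as the aldehyde 9-{4-[(tert-butyldimethylsilyl)oxy]-3-methoxyphenyl}nonanal F1. Commercially available 1,3-bis(methoxymethoxy)benzene F2 is lithiated between its two acetal oxygens by directed ortho-metalation (n-BuLi, THF, 0 °C) to [2,6-bis(methoxymethoxy)phenyl]lithium F3. F3 adds to F1 at −78 °C to give racemic 1-[2,6-bis(methoxymethoxy)phenyl]-9-{4-[(tert-butyldimethylsilyl)oxy]-3-methoxyphenyl}nonan-1-ol F4. Dess–Martin oxidation removes the transient stereocentre and gives 1-[2,6-bis(methoxymethoxy)phenyl]-9-{4-[(tert-butyldimethylsilyl)oxy]-3-methoxyphenyl}nonan-1-one F5. Methanolic HCl at 50 °C cleaves both methoxymethyl acetals and the aryl silyl ether to give 8.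

**Step 2.**
- What may go wrong: incomplete magnesium insertion into the electron-rich aryl bromide; oxidative homocoupling of the aryl Grignard reagent under copper; sluggish substitution at the alkyl bromide by the aryl copper species, which lets halogen–metal exchange and elimination of 3 compete.
- Fallback: reverse the polarity, setting out from 2 and 3 and returning at 5. Zinc dust activated with LiCl in THF inserts into 3 to give oct-7-en-1-ylzinc bromide F6. A Negishi coupling of F6 with aryl bromide 2 (Pd(OAc)2, SPhos, THF, rt to 50 °C) proceeds through a zerovalent palladium cycle that tolerates the silyl ether and the alkene, and should give 5.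

**Step 3.**
- What may go wrong: air oxidation of the electron-rich phenoxide formed under basic fluoride conditions, and carry-over of ammonium and fluoride residues that would deactivate the rhodium catalyst of step 4.
- Fallback: change the order of events, setting out from 5 with 7 and returning at 8. The hydroacylation conditions of step 4 are applied to silyl ether 5, which should give 9-{4-[(tert-butyldimethylsilyl)oxy]-3-methoxyphenyl}-1-(2,6-dihydroxyphenyl)nonan-1-one F7. Acidic methanolysis of the aryl silyl ether of F7 (HCl, MeOH, rt to 40 °C) then gives 8 with no guaiacyl phenoxide and no ammonium salt before the rhodium step.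

## Further compounds

F1 | step 4 | 9-{4-[(tert-butyldimethylsilyl)oxy]-3-methoxyphenyl}nonanal | O=CCCCCCCCCc1ccc(O[Si](C)(C)C(C)(C)C)c(OC)c1
F2 | step 4 | 1,3-bis(methoxymethoxy)benzene | COCOc1cccc(OCOC)c1
F3 | step 4 | [2,6-bis(methoxymethoxy)phenyl]lithium | [Li]c1c(OCOC)cccc1OCOC
F4 | step 4 | 1-[2,6-bis(methoxymethoxy)phenyl]-9-{4-[(tert-butyldimethylsilyl)oxy]-3-methoxyphenyl}nonan-1-ol (racemic) | COCOc1cccc(OCOC)c1C(O)CCCCCCCCc1ccc(O[Si](C)(C)C(C)(C)C)c(OC)c1
F5 | step 4 | 1-[2,6-bis(methoxymethoxy)phenyl]-9-{4-[(tert-butyldimethylsilyl)oxy]-3-methoxyphenyl}nonan-1-one | COCOc1cccc(OCOC)c1C(=O)CCCCCCCCc1ccc(O[Si](C)(C)C(C)(C)C)c(OC)c1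
F6 | step 2 | oct-7-en-1-ylzinc bromide | C=CCCCCCC[Zn]Br
F7 | step 3 | 9-{4-[(tert-butyldimethylsilyl)oxy]-3-methoxyphenyl}-1-(2,6-dihydroxyphenyl)nonan-1-one | COc1cc(CCCCCCCCC(=O)c2c(O)cccc2O)ccc1O[Si](C)(C)C(C)(C)C
A1 | alternative 1 | 2-{9-[4-(benzyloxy)-3-methoxyphenyl]nonanoyl}cyclohexane-1,3-dione | O=C1CCCC(=O)C1C(=O)CCCCCCCCc1ccc(OCc2ccccc2)c(OC)c1
A2 | alternative 1 | methyl 15-[4-(benzyloxy)-3-methoxyphenyl]-5,7-dioxopentadecanoate | COC(=O)CCCC(=O)CC(=O)CCCCCCCCc1ccc(OCc2ccccc2)c(OC)c1
A3 | alternative 2 | 1-[2,6-bis(benzyloxy)phenyl]-9-[4-(benzyloxy)-3-methoxyphenyl]nonan-1-one | COc1cc(CCCCCCCCC(=O)c2c(OCc3ccccc3)cccc2OCc2ccccc2)ccc1OCc1ccccc1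
A4 | alternative 2 | 1-[2,6-bis(benzyloxy)phenyl]ethan-1-one | CC(=O)c1c(OCc2ccccc2)cccc1OCc1ccccc1
A5 | alternative 2 | 7-[4-(benzyloxy)-3-methoxyphenyl]heptan-1-ol | OCCCCCCCc1ccc(OCc2ccccc2)c(OC)c1
A6 | alternative 3 | (E)-1-[2,6-bis(benzyloxy)phenyl]-9-(4-hydroxy-3-methoxyphenyl)non-7-en-1-one | COc1cc(C/C=C/CCCCCC(=O)c2c(OCc3ccccc3)cccc2OCc2ccccc2)ccc1O
A7 | alternative 3 | eugenol (2-methoxy-4-(prop-2-en-1-yl)phenol) | C=CCc1ccc(O)c(OC)c1
A8 | alternative 3 | 1-[2,6-bis(benzyloxy)phenyl]oct-7-en-1-one | C=CCCCCCC(=O)c1c(OCc2ccccc2)cccc1OCc1ccccc1
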